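**Retrosynthetic overview** (1-benzoxepine numbering for each half: O1, C2(Me2), C3, C4, C5, C5a(Me), C6, C7(Me), C8, C9, C9a)
1. CH2–CH2 bridge last: 9-BBN hydroboration of the 6-vinyl alcohol half, then B-alkyl Suzuki coupling with the 6-enol triflate of the 3-keto half; both halves come from one bicyclic enol triflate.
2. Oxepane (last ring formed): Shi epoxidation of a homoprenyl side chain, then 7-endo opening at the tertiary epoxide carbon by the C9a oxygen.
3. Cyclohexene ring with C7–Me and C6–OTf: one-carbon ring expansion (1,2-shift) of a cyclopentanone with 1-(trimethylsilyl)diazoethane, trapped as the enol triflate.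
4. Quaternary C5a with the chain trans to the C9a oxygen: semipinacol 1,2-alkyl shift of a cis-epoxy tertiary alcohol.
5. Epoxy alcohol: one-pot catalytic asymmetric homoprenyl-zinc addition to 2-methylcyclopent-2-enone and directed epoxidation. Ring order: cyclopentane (bought) → cyclohexene → oxepane.

Assumption: the ligand enantiomer in step 1 is the one that gives the (1S)-alkoxide 5; the sense of induction has to be confirmed on the first run, and the other ligand enantiomer is used if it is opposite.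

**Step 1**
Reactants: 1 2-methylcyclopent-2-en-1-one; 2 5-bromo-2-methylpent-2-ene
Product: 6 (1S,2R,5S)-1-methyl-2-(4-methylpent-3-en-1-yl)-6-oxabicyclo[3.1.0]hexan-2-ol, via homoprenylmagnesium bromide 3 (not isolated), via bis(homoprenyl)zinc 4 (not isolated), via zinc tertiary allylic alkoxide 5 (not isolated)
Conditions: 2, Mg, THF; ZnCl2 (0.5 equiv per Grignard), then 1,4-dioxane, filter; Ti(OiPr)4 (1.2 equiv), trans-cyclohexane-1,2-diamine bis(10-camphorsulfonamide) diol ligand (10 mol %), 1, toluene, rt; then O2 (1 atm), 0 °C; aq NH4Cl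
Reagents that add atoms: dioxygen O=O
Why: Tetravalent-titanium/bis(sulfonamide) diol catalysis adds one alkyl group of the dialkylzinc to one face of the α-branched enone (catalytic asymmetric 1,2-addition, sets the carbinol centre), and the alkylperoxide formed from the remaining alkylzinc and O2 then epoxidises the allylic alkoxide on the face of its own oxygen (directed epoxidation, sets both epoxide carbons syn to O).

**Step 2**
Reactants: 6 (1S,2R,5S)-1-methyl-2-(4-methylpent-3-en-1-yl)-6-oxabicyclo[3.1.0]hexan-2-ol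
Product: 8 (2R,3S)-2-methyl-2-(4-methylpent-3-en-1-yl)-3-[(triethylsilyl)oxy]cyclopentan-1-one, via tertiary triethylsilyl ether 7 (not isolated)
Conditions: Et3SiOTf (1.3 equiv), 2,6-lutidine (1.5 equiv), CH2Cl2, −78 → −30 °C
Reagents that add atoms: triethylsilyl trifluoromethanesulfonate CC[Si](CC)(CC)OS(=O)(=O)C(F)(F)F
Why: After O-silylation, silyl-triflate activation of the epoxide triggers a semipinacol rearrangement (1,2-alkyl shift of the Suzuki–Tsuchihashi type) in which the homoprenyl group, anti-periplanar to the breaking C–O bond, migrates with inversion at the epoxide carbon, so the new quaternary centre carries the chain trans to the retained C–O bond (methyl cis to O) and the silyl group ends on that oxygen.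

**Step 3**
Reactants: 8 (2R,3S)-2-methyl-2-(4-methylpent-3-en-1-yl)-3-[(triethylsilyl)oxy]cyclopentan-1-one
Product: 10 (5S,6R)-2,6-dimethyl-6-(4-methylpent-3-en-1-yl)-5-[(triethylsilyl)oxy]cyclohex-1-en-1-yl trifluoromethanesulfonate, via ring-expanded trimethylsilyl enol ether 9 (not isolated)
Conditions: Me3SiC(N2)CH3 (1.5 equiv, hexane solution freshly made from Me3SiCHN2, n-BuLi, MeI), Sc(OTf)3 (10 mol %), toluene, −40 → 0 °C; then KOtBu (1.1 equiv), THF, −20 °C; PhNTf2 (1.2 equiv), −20 → 0 °C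
Reagents that add atoms: 1-(trimethylsilyl)diazoethane CC(=[N+]=[N-])[Si](C)(C)C; N-phenylbis(trifluoromethanesulfonimide) O=S(=O)(N(c1ccccc1)S(=O)(=O)C(F)(F)F)C(F)(F)F
Why: Proposed new method: Sc(OTf)3 activates the ketone, the diazo carbon adds, and loss of N2 drives a 1,2-shift of the less substituted ring CH2 (the quaternary, β-silyloxy α-carbon should migrate much more slowly), giving a ring-expanded α-silyl ketone that undergoes 1,3-Brook shift to the tetrasubstituted enol silane 9, whose potassium enolate is O-triflated with no regiochemical choice; the closest known chemistry is the trivalent-scandium-catalysed homologation of cycloalkanones with trimethylsilyldiazomethane (enol silane products) and with disubstituted diazoalkanes (α-quaternary ketones), which as far as I know has not been run with a C-silyl C-alkyl diazoalkane on an α-quaternary ketone or carried through to an enol triflate, and no new stereocentre is formed.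

**Step 4**
Reactants: 10 (5S,6R)-2,6-dimethyl-6-(4-methylpent-3-en-1-yl)-5-[(triethylsilyl)oxy]cyclohex-1-en-1-yl trifluoromethanesulfonate
Product: 11 (5S,6R)-6-{2-[(2R)-3,3-dimethyloxiran-2-yl]ethyl}-2,6-dimethyl-5-[(triethylsilyl)oxy]cyclohex-1-en-1-yl trifluoromethanesulfonate
Conditions: D-fructose-derived Shi ketone (0.3 equiv), Oxone (2KHSO5·KHSO4·K2SO4), K2CO3, Bu4NHSO4, MeCN/dimethoxymethane/aq borate buffer (pH 10.5), 0 °C
Reagents that add atoms: potassium peroxymonosulfate [K+].[O-]S(=O)(=O)OO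
Why: Shi asymmetric epoxidation by the chiral dioxirane attacks only the electron-rich trisubstituted side-chain alkene (the enol triflate alkene is electron-poor) and sets the (R) epoxide carbon under reagent control.

**Step 5**
Reactants: 11 (5S,6R)-6-{2-[(2R)-3,3-dimethyloxiran-2-yl]ethyl}-2,6-dimethyl-5-[(triethylsilyl)oxy]cyclohex-1-en-1-yl trifluoromethanesulfonate
Product: 13 (3R,5aR,9aS)-3-hydroxy-2,2,5a,7-tetramethyl-2,3,4,5,5a,8,9,9a-octahydro-1-benzoxepin-6-yl trifluoromethanesulfonate, via 3-O-triethylsilyl oxepane 12 (not isolated)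
Conditions: Et3SiOTf (0.3 equiv), 2,6-di-tert-butyl-4-methylpyridine (0.4 equiv), MeNO2, −25 °C; then 1 M HCl in MeOH, 0 °C
Reagents that add atoms: none
Why: Silyl-triflate activation gives the epoxide SN1-like character at its tertiary carbon, so the silyl ether oxygen attacks there (7-endo epoxide-opening etherification with silyl transfer), C3 keeps its epoxide oxygen with retention as the (3R) alcohol after acid methanolysis, and the ring fusion is trans because chain and oxygen were already trans.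

**Step 6**
Reactants: 13 (3R,5aR,9aS)-3-hydroxy-2,2,5a,7-tetramethyl-2,3,4,5,5a,8,9,9a-octahydro-1-benzoxepin-6-yl trifluoromethanesulfonate; 14 potassium vinyltrifluoroborate
Product: 15 (3R,5aS,9aS)-6-ethenyl-2,2,5a,7-tetramethyl-2,3,4,5,5a,8,9,9a-octahydro-1-benzoxepin-3-ol
Conditions: 14 (1.5 equiv), PdCl2(dppf)·CH2Cl2 (5 mol %; dppf = 1,1'-bis(diphenylphosphino)ferrocene), Cs2CO3 (3 equiv), THF/H2O 9:1, 70 °C
Reagents that add atoms: none
Why: Suzuki–Miyaura vinylation of the enol triflate installs the two bridge carbons and tolerates the free alcohol.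

**Step 7**
Reactants: 13 (3R,5aR,9aS)-3-hydroxy-2,2,5a,7-tetramethyl-2,3,4,5,5a,8,9,9a-octahydro-1-benzoxepin-6-yl trifluoromethanesulfonate
Product: 16 (5aR,9aS)-2,2,5a,7-tetramethyl-3-oxo-2,3,4,5,5a,8,9,9a-octahydro-1-benzoxepin-6-yl trifluoromethanesulfonate
Conditions: Dess–Martin periodinane (1.3 equiv), NaHCO3, CH2Cl2, rt
Reagents that add atoms: none
Why: Dess–Martin oxidation turns the secondary alcohol into the oxepan-3-one of the keto half without touching the enol triflate.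

**Step 8**
Reactants: 15 (3R,5aS,9aS)-6-ethenyl-2,2,5a,7-tetramethyl-2,3,4,5,5a,8,9,9a-octahydro-1-benzoxepin-3-ol; 16 (5aR,9aS)-2,2,5a,7-tetramethyl-3-oxo-2,3,4,5,5a,8,9,9a-octahydro-1-benzoxepin-6-yl trifluoromethanesulfonate
Product: 18 target, via B-alkyl-9-borabicyclononane 17 (not isolated)
Conditions: 9-BBN-H (2.3 equiv), THF, 0 °C → rt; then 3 M aq K3PO4, 16, PdCl2(dppf)·CH2Cl2 (10 mol %), AsPh3 (10 mol %), DMF, 50 °C
Reagents that add atoms: none
Why: 9-BBN hydroborates only the terminal vinyl carbon (the tetrasubstituted ring alkene is inert; the hydroxyl is carried as its borinate), and B-alkyl Suzuki–Miyaura coupling of the primary alkylborane with the enol triflate forms the CH2–CH2 bridge with both tetrasubstituted alkenes in place.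

**Compound list**
1 | 2-methylcyclopent-2-en-1-one | CC1=CCCC1=O | starting material
2 | 5-bromo-2-methylpent-2-ene | CC(C)=CCCBr | starting material
3 | (4-methylpent-3-en-1-yl)magnesium bromide | CC(C)=CCC[Mg]Br | intermediate
4 | bis(4-methylpent-3-en-1-yl)zinc | CC(C)=CCC[Zn]CCC=C(C)C | intermediate
5 | alkylzinc alkoxide of (1S)-2-methyl-1-(4-methylpent-3-en-1-yl)cyclopent-2-en-1-ol | CC(C)=CCC[C@@]1(O[Zn]CCC=C(C)C)CCC=C1C | intermediate
6 | (1S,2R,5S)-1-methyl-2-(4-methylpent-3-en-1-yl)-6-oxabicyclo[3.1.0]hexan-2-ol (OH and epoxide O cis) | CC(C)=CCC[C@@]1(O)CC[C@@H]2O[C@]12C | intermediate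
7 | triethyl{[(1S,2R,5S)-1-methyl-2-(4-methylpent-3-en-1-yl)-6-oxabicyclo[3.1.0]hexan-2-yl]oxy}silane | CC(C)=CCC[C@@]1(O[Si](CC)(CC)CC)CC[C@@H]2O[C@]12C | intermediate
8 | (2R,3S)-2-methyl-2-(4-methylpent-3-en-1-yl)-3-[(triethylsilyl)oxy]cyclopentan-1-one (silyloxy cis to methyl) | O=C1CC[C@H](O[Si](CC)(CC)CC)[C@@]1(C)CCC=C(C)C | intermediate
9 | trimethyl{[(5S,6R)-2,6-dimethyl-6-(4-methylpent-3-en-1-yl)-5-(triethylsilyloxy)cyclohex-1-en-1-yl]oxy}silane | C[Si](C)(C)OC1=C(C)CC[C@H](O[Si](CC)(CC)CC)[C@@]1(C)CCC=C(C)C | intermediate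
10 | (5S,6R)-2,6-dimethyl-6-(4-methylpent-3-en-1-yl)-5-[(triethylsilyl)oxy]cyclohex-1-en-1-yl trifluoromethanesulfonate | O=S(=O)(OC1=C(C)CC[C@H](O[Si](CC)(CC)CC)[C@@]1(C)CCC=C(C)C)C(F)(F)F | intermediate
11 | (5S,6R)-6-{2-[(2R)-3,3-dimethyloxiran-2-yl]ethyl}-2,6-dimethyl-5-[(triethylsilyl)oxy]cyclohex-1-en-1-yl trifluoromethanesulfonate | O=S(=O)(OC1=C(C)CC[C@H](O[Si](CC)(CC)CC)[C@@]1(C)CC[C@H]2OC2(C)C)C(F)(F)F | intermediate
12 | (3R,5aR,9aS)-2,2,5a,7-tetramethyl-3-[(triethylsilyl)oxy]-2,3,4,5,5a,8,9,9a-octahydro-1-benzoxepin-6-yl trifluoromethanesulfonate | O=S(=O)(OC1=C(C)CC[C@@H]2OC(C)(C)[C@H](O[Si](CC)(CC)CC)CC[C@@]12C)C(F)(F)F | intermediate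
13 | (3R,5aR,9aS)-3-hydroxy-2,2,5a,7-tetramethyl-2,3,4,5,5a,8,9,9a-octahydro-1-benzoxepin-6-yl trifluoromethanesulfonate (trans-fused) | O=S(=O)(OC1=C(C)CC[C@@H]2OC(C)(C)[C@H](O)CC[C@@]12C)C(F)(F)F | intermediate
14 | potassium vinyltrifluoroborate | [K+].C=C[B-](F)(F)F | starting material
15 | (3R,5aS,9aS)-6-ethenyl-2,2,5a,7-tetramethyl-2,3,4,5,5a,8,9,9a-octahydro-1-benzoxepin-3-ol | C=CC1=C(C)CC[C@@H]2OC(C)(C)[C@H](O)CC[C@@]12C | intermediate
16 | (5aR,9aS)-2,2,5a,7-tetramethyl-3-oxo-2,3,4,5,5a,8,9,9a-octahydro-1-benzoxepin-6-yl trifluoromethanesulfonate | O=S(=O)(OC1=C(C)CC[C@@H]2OC(C)(C)C(=O)CC[C@@]12C)C(F)(F)F | intermediate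
17 | 9-{2-[(3R,5aS,9aS)-benzoxepin-6-yl]ethyl}-9-borabicyclo[3.3.1]nonane derived from 15, 3-hydroxyl as its 9-BBN borinate | B1(CCC3=C(C)CC[C@@H]4OC(C)(C)[C@H](OB5C6CCCC5CCC6)CC[C@@]34C)C2CCCC1CCC2 | intermediate
18 | target | CC1=C(CCC2=C(C)CC[C@@H]3OC(C)(C)[C@H](O)CC[C@@]23C)[C@]2(C)CCC(=O)C(C)(C)O[C@H]2CC1 | target

**Total step count:** 8. **Longest linear sequence:** 7 (steps 1–5, then 6 or 7, then 8).

**Three steps most likely to fail**

Step 3 (the proposed new ring expansion). The carbonyl sits next to a quaternary carbon and the diazoalkane is disubstituted, so addition may be slow, and oxirane formation or migration of the wrong carbon could compete. Fallback with known chemistry, from 8 back to 10: commercial Me3SiCHN2 with BF3·OEt2 (CH2Cl2, −78 °C) ring-expands 8 by CH2 migration to (2R,3S)-2-methyl-2-(4-methylpent-3-en-1-yl)-3-[(triethylsilyl)oxy]-6-(trimethylsilyl)cyclohexan-1-one F1. K2CO3 in MeOH at 0 °C removes the C-silyl group to give (2R,3S)-2-methyl-2-(4-methylpent-3-en-1-yl)-3-[(triethylsilyl)oxy]cyclohexan-1-one F2. LiN(iPr)2 then MeI gives the 6-methyl ketone (2R,3S)-2,6-dimethyl-2-(4-methylpent-3-en-1-yl)-3-[(triethylsilyl)oxy]cyclohexan-1-one F3 as C6 epimers, and KN(SiMe3)2 then PhNTf2 gives 10. This costs two extra steps.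

Step 5 (7-endo epoxide opening). Attack at the secondary carbon (6-exo) or a 1,2-hydride shift of the tertiary cation to an isopropyl ketone may compete. Fallback without an epoxide, from 10 back to 16 and 13: HF·pyridine in THF frees the alcohol (5S,6R)-5-hydroxy-2,6-dimethyl-6-(4-methylpent-3-en-1-yl)cyclohex-1-en-1-yl trifluoromethanesulfonate F4. Hg(O2CCF3)2 in MeNO2, then aqueous NaCl, closes the oxepane in the Markovnikov sense to the organomercurial (5aR,9aS)-3-(chloromercurio)-2,2,5a,7-tetramethyl-2,3,4,5,5a,8,9,9a-octahydro-1-benzoxepin-6-yl trifluoromethanesulfonate F5. NaBH4/O2 in DMF gives the C3-epimeric alcohols (5aR,9aS)-3-hydroxy-2,2,5a,7-tetramethyl-2,3,4,5,5a,8,9,9a-octahydro-1-benzoxepin-6-yl trifluoromethanesulfonate F6. Dess–Martin oxidation converges both epimers on 16, and reduction of the needed part of 16 with BH3·SMe2 and the (S)-2-methyl-CBS-oxazaborolidine (expected to give the 3R alcohol) returns to 13.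

Step 8 (B-alkyl Suzuki coupling at a tetrasubstituted enol triflate flanked by a quaternary carbon). Oxidative addition or transmetalation may be slow, and β-hydride loss from the alkyl–palladium intermediate may compete. Fallback through an alkyne, from 13 and 16 back to 18: Sonogashira coupling of 13 with ethynyltrimethylsilane (Pd(PPh3)4, CuI, iPr2NH) gives (3R,5aS,9aS)-2,2,5a,7-tetramethyl-6-[(trimethylsilyl)ethynyl]-2,3,4,5,5a,8,9,9a-octahydro-1-benzoxepin-3-ol F7. K2CO3 in MeOH gives the terminal enyne (3R,5aS,9aS)-6-ethynyl-2,2,5a,7-tetramethyl-2,3,4,5,5a,8,9,9a-octahydro-1-benzoxepin-3-ol F8. A second Sonogashira coupling with 16 gives the dienyne (5aS,9aS)-6-{[(3R,5aS,9aS)-3-hydroxy-2,2,5a,7-tetramethyl-2,3,4,5,5a,8,9,9a-octahydro-1-benzoxepin-6-yl]ethynyl}-2,2,5a,7-tetramethyl-4,5,5a,8,9,9a-hexahydro-1-benzoxepin-3(2H)-one F9. Diimide from KO2CN=NCO2K and AcOH saturates only the alkyne and leaves both tetrasubstituted alkenes and the ketone, giving 18.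

**Further compounds**
F1 | step 3 | (2R,3S)-2-methyl-2-(4-methylpent-3-en-1-yl)-3-[(triethylsilyl)oxy]-6-(trimethylsilyl)cyclohexan-1-one (C6 epimers) | O=C1C([Si](C)(C)C)CC[C@H](O[Si](CC)(CC)CC)[C@@]1(C)CCC=C(C)C
F2 | step 3 | (2R,3S)-2-methyl-2-(4-methylpent-3-en-1-yl)-3-[(triethylsilyl)oxy]cyclohexan-1-one | O=C1CCC[C@H](O[Si](CC)(CC)CC)[C@@]1(C)CCC=C(C)C
F3 | step 3 | (2R,3S)-2,6-dimethyl-2-(4-methylpent-3-en-1-yl)-3-[(triethylsilyl)oxy]cyclohexan-1-one (C6 epimers) | O=C1C(C)CC[C@H](O[Si](CC)(CC)CC)[C@@]1(C)CCC=C(C)C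
F4 | step 5 | (5S,6R)-5-hydroxy-2,6-dimethyl-6-(4-methylpent-3-en-1-yl)cyclohex-1-en-1-yl trifluoromethanesulfonate | O=S(=O)(OC1=C(C)CC[C@H](O)[C@@]1(C)CCC=C(C)C)C(F)(F)F
F5 | step 5 | (5aR,9aS)-3-(chloromercurio)-2,2,5a,7-tetramethyl-2,3,4,5,5a,8,9,9a-octahydro-1-benzoxepin-6-yl trifluoromethanesulfonate (C3 epimers) | O=S(=O)(OC1=C(C)CC[C@@H]2OC(C)(C)C([Hg]Cl)CC[C@@]12C)C(F)(F)F
F6 | step 5 | (5aR,9aS)-3-hydroxy-2,2,5a,7-tetramethyl-2,3,4,5,5a,8,9,9a-octahydro-1-benzoxepin-6-yl trifluoromethanesulfonate (C3 epimers) | O=S(=O)(OC1=C(C)CC[C@@H]2OC(C)(C)C(O)CC[C@@]12C)C(F)(F)F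
F7 | step 8 | (3R,5aS,9aS)-2,2,5a,7-tetramethyl-6-[(trimethylsilyl)ethynyl]-2,3,4,5,5a,8,9,9a-octahydro-1-benzoxepin-3-ol | C[Si](C)(C)C#CC1=C(C)CC[C@@H]2OC(C)(C)[C@H](O)CC[C@@]12C
F8 | step 8 | (3R,5aS,9aS)-6-ethynyl-2,2,5a,7-tetramethyl-2,3,4,5,5a,8,9,9a-octahydro-1-benzoxepin-3-ol | C#CC1=C(C)CC[C@@H]2OC(C)(C)[C@H](O)CC[C@@]12C
F9 | step 8 | (5aS,9aS)-6-{[(3R,5aS,9aS)-3-hydroxy-2,2,5a,7-tetramethyl-2,3,4,5,5a,8,9,9a-octahydro-1-benzoxepin-6-yl]ethynyl}-2,2,5a,7-tetramethyl-4,5,5a,8,9,9a-hexahydro-1-benzoxepin-3(2H)-one | C(#CC1=C(C)CC[C@@H]2OC(C)(C)[C@H](O)CC[C@@]12C)C3=C(C)CC[C@@H]4OC(C)(C)C(=O)CC[C@@]34C
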